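The runs stem from a simulated flask for substances that don't exist; the scatter is artificial.

A small charge of catalyst, 1.3 mM, had to turn over 0.26 M of substrate while 2.2 mM of added ligand stood ready to park it as idle complex.

| flask | substrate | gas phase | catalyst | added ligand | remark | time |
|---|---|---|---|---|---|---|
| maple | 0.26 M | 81 mM (held) | 0.87 mM | 2.2 mM | run made earlier |  |
| alder | 0.26 M | 81 mM (held) | 2 mM | 2.2 mM | run made earlier |  |
| ash | 0.26 M | 81 mM (held) | 1.3 mM | 1.1 mM | run made earlier |  |
| flask | 0.26 M | 81 mM (held) | 1.3 mM | 2.2 mM |  | 5.0 d |

- maple (time / d: over-reaction product / %, substrate / %, target / %): 0.208: 0, 97.1, 4.6; 0.625: 2.6, 83.5, 14.9; 1.04: 0.5, 72.7, 26.1; 1.67: 0, 60.4, 39.3; 2.50: 0.1, 43.6, 56.6; 3.00: 2.3, 37.6, 60.6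
- alder (time / d: over-reaction product / %, substrate / %, target / %): 0.250: 0, 84.0, 14.1; 0.417: 0, 75.8, 26.1; 0.625: 0, 62.4, 38.7; 1.04: 0.2, 42.0, 56.6; 1.67: 3.9, 22.9, 72.7; 3.00: 9.4, 5.8, 85.0
- ash (time / d: over-reaction product / %, substrate / %, target / %): 0.625: 0.1, 65.0, 36.0; 1.25: 1.1, 38.7, 60.2; 1.67: 4.2, 26.0, 70.3; 2.50: 5.6, 12.4, 82.5; 3.00: 9.6, 8.7, 85.6

(each reading ± 1 percentage point)

- amounts and yields of target count crystals too
- given per volume of solution although it is solid: crystals
- at the start none of the gas is dissolved
- what was read earlier has a scatter of 1 percentage point, one standard deviation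
- reactions considered so far: catalyst + target -> catalyst + over-reaction product; crystals <-> target; substrate + dissolved gas + catalyst -> catalyst + target; gas phase <-> dissolved gas; catalyst + added ligand <-> idle complex
- the concentration of target that is asked is that of its free form alone

1. concentration of over-reaction product at 5.0 d, in M
2. concentration of substrate at 5.0 d, in M
3. concentration of target (only what is free in solution, in the first phase) at 5.0 d, in M
4. concentration of dissolved gas at 5.0 d, in M

How fast did substrate go in this flask? The maple and alder runs carried the flask's ligand charge, and their substrate fell roughly exponentially, so I took the logarithm of charged over remaining substrate, per day, at their last readings. Maple gave 0.326 d⁻¹ and alder 0.949 d⁻¹. That is 2.91 times the rate on 2.30 times the catalyst, which is how a parking ligand shows. Interpolating on the catalyst charge put the flask at 0.563 d⁻¹; I call this pace, the pseudo-first-order loss of substrate at the charged amounts.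

How far did that carry the flask? Pace times time came to 2.82, leaving 5.96% of the substrate, or 0.0155 M.

Where did the rest stand? Over-reaction runs on the same catalyst, and alder's last reading had nearly the same pace times time, 2.85. So I took alder's readings: over-reaction product 0.0244 M and target 0.221 M, which I counted as dissolved. Substrate, which draws on dissolved gas, stood by my reckoning at 5.96% of its charge, so I put c(dissolved gas) near 81 mM.

The forecast, noting “The data barely show a solubility cap”, said c(over-reaction product) 0.024 M, c(substrate) 0.02 M, c(target) 0.16 M and c(dissolved gas) 0.008 M; mine parted from it on the last three.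

The flask gave c(over-reaction product) 0.0214 M, c(substrate) 0.0156 M, c(target) 0.223 M and c(dissolved gas) 0.0800 M.

    catalyst + target → catalyst + over-reaction product (k = 2.40 M⁻¹ h⁻¹)
    crystals ⇌ target, rate k2*(cs2 - [target]) while solid is left; crystals form when [target] > cs2 (solubility = 0.250 M, k = 1.20 h⁻¹)
    substrate + dissolved gas + catalyst → catalyst + target (k = 670 M⁻² h⁻¹)
    gas phase ⇌ dissolved gas, rate k4*(csat - [dissolved gas]) (kL = 0.430 h⁻¹)
    catalyst + added ligand ⇌ idle complex, settled at all times (K = 1300 M⁻¹)

Read back from the result, the flask's pace was 0.562 d⁻¹. Parking as idle complex, together with the time given, held c(over-reaction product) at 0.0214 M; without parking it reached 0.0696 M. At the asked time 36.0% of the catalyst stood free here, against 52.8% in a neighbour flask with added ligand cut to 0.0013 M. Scaling my pace by that ratio gives 0.826 d⁻¹ and 1.60% of substrate left; that neighbour kept 1.6%.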